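The C3 hydroxymethyl and C4 guaiacylmethyl groups of the target oxolane (O1, C2 aryl, C3 CH2OH, C4 benzyl, C5) are cis. Tying the hydroxymethyl oxygen to the benzylic carbon creates a second oxolane, ring B, fused across C3–C4, and a five–five fusion must be cis. The route therefore disconnects the C4–benzylic carbon bond. A rhodium carbene at C4 of an α-diazo-γ-butyrolactone (C5 as carbonyl; C2 aryl and C3 arm trans, set by an auxiliary aldol) inserts into the benzylic C–H of a silylated vanillyl ether on the C3 arm. One operation forms that bond, ring B and the C4 configuration. Ring B is later opened reductively at its phenolic benzylic C–O bond.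

Key step: step 10

Remark: C2–C5 above are the atoms of the target oxolane; lactones and bicycles below carry their own ring numbering. Metal enolates, N-lithio species and metal alkoxides are treated as salts of the numbered compounds and are not numbered. Compounds 1 and 2 are taken as purchased.

Step 1
Reactants: 1 (S)-4-benzyl-1,3-oxazolidin-2-one; 2 methyl 4-chloro-4-oxobutanoate
Product: 3 methyl 4-[(4S)-4-benzyl-2-oxo-1,3-oxazolidin-3-yl]-4-oxobutanoate
Conditions: n-BuLi, THF, −78 °C; then 2, −78 → 0 °C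
Reagents that add atoms: none
Why: N-acylation of the lithiated oxazolidinone (loading of the Evans auxiliary) occurs at the acid chloride, which is far more electrophilic than the methyl ester, and leaves the auxiliary stereocentre untouched.

Step 2
Reactants: 3 methyl 4-[(4S)-4-benzyl-2-oxo-1,3-oxazolidin-3-yl]-4-oxobutanoate; 4 3,4,5-trimethoxybenzaldehyde
Product: 6 (4S)-4-benzyl-3-{[(2S,3S)-5-oxo-2-(3,4,5-trimethoxyphenyl)oxolan-3-yl]carbonyl}-1,3-oxazolidin-2-one, via syn-aldol adduct 5 (not isolated)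
Conditions: Bu2BOTf, i-Pr2NEt, CH2Cl2, 0 °C; 4, −78 → 0 °C; pH 7 buffer, MeOH, 30% H2O2, 0 °C; then p-TsOH·H2O (cat.), CH2Cl2, rt
Reagents that add atoms: none
Why: Evans syn aldol: the Z boron enolate formed on the imide side reacts through a chair Zimmerman–Traxler transition state on the face remote from the auxiliary benzyl group, which sets both new centres (S at the carbinol carbon, S at the α-carbon), and the γ-hydroxy ester then lactonises with retention to the 2,3-trans lactone.

Step 3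
Reactants: 6 (4S)-4-benzyl-3-{[(2S,3S)-5-oxo-2-(3,4,5-trimethoxyphenyl)oxolan-3-yl]carbonyl}-1,3-oxazolidin-2-one
Product: 8 (2S,3S)-5-oxo-2-(3,4,5-trimethoxyphenyl)oxolane-3-carboxylic acid, via peroxy acid 7 (not isolated)
Conditions: LiOH, 30% H2O2, THF/H2O, 0 °C; aq. Na2SO3; then aq. HCl to pH 1
Reagents that add atoms: hydrogen peroxide, OO (source of the peroxy oxygen atoms of 7 and of the hydroxyl oxygen of 8)
Why: Hydroperoxide cleavage of an N-acyl oxazolidinone attacks the exocyclic carbonyl selectively, sulfite reduces the peroxy acid, and the final acidification re-closes any lactone opened by hydroxide, so both stereocentres are carried through.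

Step 4
Reactants: 8 (2S,3S)-5-oxo-2-(3,4,5-trimethoxyphenyl)oxolane-3-carboxylic acid
Product: 9 (4R,5S)-4-(hydroxymethyl)-5-(3,4,5-trimethoxyphenyl)oxolan-2-one
Conditions: BH3·SMe2, THF, 0 °C → rt; MeOH quench
Reagents that add atoms: none
Why: Chemoselective borane reduction of the carboxylic acid through its acyloxyborane is much faster than reduction of the lactone, and neither centre is touched (the change of descriptor from S to R at the former C3 reflects priorities only).

Step 5
Reactants: 10 vanillin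
Product: 11 4-{[tert-butyl(dimethyl)silyl]oxy}-3-methoxybenzaldehyde
Conditions: TBSCl, imidazole, DMF, rt
Reagents that add atoms: tert-butyl(chloro)dimethylsilane, CC(C)(C)[Si](C)(C)Cl
Why: Imidazole-mediated O-silylation masks the phenol, whose O–H would otherwise intercept the rhodium carbene by O–H insertion.

Step 6
Reactants: 11 4-{[tert-butyl(dimethyl)silyl]oxy}-3-methoxybenzaldehyde
Product: 12 (4-{[tert-butyl(dimethyl)silyl]oxy}-3-methoxyphenyl)methanol
Conditions: NaBH4, MeOH/THF, 0 °C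
Reagents that add atoms: none
Why: Borohydride reduction of the aryl aldehyde to the benzylic alcohol is fast at 0 °C and leaves the aryl silyl ether alone.

Step 7
Reactants: 12 (4-{[tert-butyl(dimethyl)silyl]oxy}-3-methoxyphenyl)methanol
Product: 13 (4-{[tert-butyl(dimethyl)silyl]oxy}-3-methoxyphenyl)methyl 2,2,2-trichloroethanimidate
Conditions: Cl3CCN, DBU (cat.), CH2Cl2, 0 °C
Reagents that add atoms: trichloroacetonitrile, ClC(Cl)(Cl)C#N
Why: Base-catalysed addition of the alcohol to the nitrile (trichloroacetimidate formation) gives a benzyl donor that mild acid can activate.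

Step 8
Reactants: 9 (4R,5S)-4-(hydroxymethyl)-5-(3,4,5-trimethoxyphenyl)oxolan-2-one; 13 (4-{[tert-butyl(dimethyl)silyl]oxy}-3-methoxyphenyl)methyl 2,2,2-trichloroethanimidate
Product: 14 (4R,5S)-4-{[(4-{[tert-butyl(dimethyl)silyl]oxy}-3-methoxyphenyl)methoxy]methyl}-5-(3,4,5-trimethoxyphenyl)oxolan-2-one
Conditions: CSA (10 mol %), CH2Cl2, 0 °C → rt
Reagents that add atoms: none
Why: Acid-catalysed O-benzylation by a trichloroacetimidate proceeds through the para-silyloxy-stabilised benzylic cation and avoids alkoxide conditions, under which the hydroxymethyl lactone would suffer acyl migration to the isomeric lactone.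

Step 9
Reactants: 14 (4R,5S)-4-{[(4-{[tert-butyl(dimethyl)silyl]oxy}-3-methoxyphenyl)methoxy]methyl}-5-(3,4,5-trimethoxyphenyl)oxolan-2-one
Product: 16 (4R,5S)-3-diazo-4-{[(4-{[tert-butyl(dimethyl)silyl]oxy}-3-methoxyphenyl)methoxy]methyl}-5-(3,4,5-trimethoxyphenyl)oxolan-2-one, via trifluoroacetyl lactone 15 (not isolated)
Conditions: LiN(SiMe3)2, THF, −78 °C; CF3CO2CH2CF3, −78 °C; aq. NH4Cl; then 4-AcNHC6H4SO2N3, Et3N, H2O (1 equiv), MeCN, rt
Reagents that add atoms: 2,2,2-trifluoroethyl trifluoroacetate, O=C(OCC(F)(F)F)C(F)(F)F (its trifluoroacetyl group is present only in 15); 4-acetamidobenzenesulfonyl azide, CC(=O)Nc1ccc(cc1)S(=O)(=O)N=[N+]=[N-] (supplies the two diazo nitrogen atoms)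
Why: Detrifluoroacetylative diazo transfer (Claisen-type trifluoroacetylation of the lactone enolate, then Regitz-type transfer in which the activating acyl group leaves on the sulfonamide) installs the diazo group at C3 without touching C4 or C5, because the enolate has no β leaving group.

Step 10
Reactants: 16 (4R,5S)-3-diazo-4-{[(4-{[tert-butyl(dimethyl)silyl]oxy}-3-methoxyphenyl)methoxy]methyl}-5-(3,4,5-trimethoxyphenyl)oxolan-2-one
Product: 17 (3S,3aR,6R,6aS)-6-(4-{[tert-butyl(dimethyl)silyl]oxy}-3-methoxyphenyl)-3-(3,4,5-trimethoxyphenyl)tetrahydro-1H,3H-furo[3,4-c]furan-1-one (cis-fused; trimethoxyphenyl exo; silyloxyaryl endo)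
Conditions: Rh2(OAc)4 (2 mol %), CH2Cl2, 40 °C, slow addition of 16
Reagents that add atoms: none
Why: Rh2(OAc)4 expels N2 from 16 to give an electrophilic lactone-substituted rhodium carbene, which inserts through a concerted, asynchronous three-centre transition state into the benzylic ether C–H bond five atoms away, forming the C6–C6a bond and releasing the catalyst. The closest known reaction type is the dirhodium tetracarboxylate-catalysed 1,5 C–H insertion of α-diazo-γ-butyrolactones into benzylic ether C–H bonds, which gives endo,exo-furofuranones. Ring B (O5, C6, C6a, C3a, C4) closes by this 1,5-insertion as a five-membered ring annulated onto the existing lactone. The ring-fusion centre C6a is controlled by the existing centre C3a, because the tether reaches the carbene only from its own face and a trans five–five fusion is prohibitively strained; the benzylic centre C6 is expected with its aryl endo by analogy with related insertions, and is of no consequence since it later becomes CH2. The step needs 1,5-insertion to outrun 1,2-hydride migration from C3a–H and carbene dimerisation: the C–H bond is doubly activated by the ether oxygen and the electron-rich arene, it is the only C–H bond whose insertion gives an unstrained ring, and slow addition keeps the diazo concentration low.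

Step 11
Reactants: 17 (3S,3aR,6R,6aS)-6-(4-{[tert-butyl(dimethyl)silyl]oxy}-3-methoxyphenyl)-3-(3,4,5-trimethoxyphenyl)tetrahydro-1H,3H-furo[3,4-c]furan-1-one
Product: 18 (3S,3aR,6R,6aS)-6-(4-{[tert-butyl(dimethyl)silyl]oxy}-3-methoxyphenyl)-3-(3,4,5-trimethoxyphenyl)tetrahydro-1H,3H-furo[3,4-c]furan-1-ol (anomer mixture at C1)
Conditions: i-Bu2AlH, CH2Cl2, −78 °C; aq. potassium sodium tartrate
Reagents that add atoms: none
Why: Partial reduction of a γ-lactone by i-Bu2AlH stops at the lactol because the tetrahedral aluminium alkoxide is stable at −78 °C, and the aryl silyl ether and both benzylic ethers are inert to the hydride.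

Step 12
Reactants: 18 (3S,3aR,6R,6aS)-6-(4-{[tert-butyl(dimethyl)silyl]oxy}-3-methoxyphenyl)-3-(3,4,5-trimethoxyphenyl)tetrahydro-1H,3H-furo[3,4-c]furan-1-ol
Product: 19 (1R,3aR,4S,6aR)-1-(4-{[tert-butyl(dimethyl)silyl]oxy}-3-methoxyphenyl)-4-(3,4,5-trimethoxyphenyl)tetrahydro-1H,3H-furo[3,4-c]furan
Conditions: Et3SiH, BF3·OEt2, CH2Cl2, −78 °C; aq. NaHCO3
Reagents that add atoms: none
Why: Lactol deoxygenation by ionic hydrogenation: BF3 ionises the anomeric hydroxyl to a ring oxocarbenium ion at −78 °C, well below the temperature at which the benzylic ethers ionise, and Et3SiH reduces it to the CH2 group of ring A without touching a stereocentre.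

Step 13
Reactants: 19 (1R,3aR,4S,6aR)-1-(4-{[tert-butyl(dimethyl)silyl]oxy}-3-methoxyphenyl)-4-(3,4,5-trimethoxyphenyl)tetrahydro-1H,3H-furo[3,4-c]furan
Product: 20 2-methoxy-4-[(1R,3aR,4S,6aR)-4-(3,4,5-trimethoxyphenyl)tetrahydro-1H,3H-furo[3,4-c]furan-1-yl]phenol
Conditions: Bu4NF, THF, 0 °C; aq. NH4Cl
Reagents that add atoms: none
Why: Fluoride-induced desilylation of the aryl silyl ether is driven by the Si–F bond and the phenoxide leaving group, and nothing else in the molecule responds to fluoride.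

Step 14
Reactants: 20 2-methoxy-4-[(1R,3aR,4S,6aR)-4-(3,4,5-trimethoxyphenyl)tetrahydro-1H,3H-furo[3,4-c]furan-1-yl]phenol
Product: 21 4-{[(3R,4R,5S)-4-(hydroxymethyl)-5-(3,4,5-trimethoxyphenyl)oxolan-3-yl]methyl}-2-methoxyphenol
Conditions: Et3SiH, CF3CO2H, CH2Cl2, −20 → 0 °C; aq. NaHCO3
Reagents that add atoms: none
Why: Ionic hydrogenation of a benzylic ether: protonation and C1–O2 ionisation in ring B give a para-hydroxybenzylic cation (a protonated quinone methide) that Et3SiH reduces to ArCH2 while the ring oxygen is released as the hydroxymethyl group, and only this carbon ionises because the trimethoxyphenyl-bearing carbon has no free para hydroxyl and its para methoxy group is twisted out of conjugation by its two neighbours, so the three oxolane centres stay as set.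

Compound list
1 | (S)-4-benzyl-1,3-oxazolidin-2-one | O=C1N[C@@H](Cc2ccccc2)CO1 | starting material
2 | methyl 4-chloro-4-oxobutanoate | COC(=O)CCC(=O)Cl | starting material
3 | methyl 4-[(4S)-4-benzyl-2-oxo-1,3-oxazolidin-3-yl]-4-oxobutanoate | COC(=O)CCC(=O)N1[C@@H](Cc2ccccc2)COC1=O | intermediate
4 | 3,4,5-trimethoxybenzaldehyde | COc1cc(C=O)cc(OC)c1OC | starting material
5 | methyl (3S)-4-[(4S)-4-benzyl-2-oxo-1,3-oxazolidin-3-yl]-3-[(S)-hydroxy(3,4,5-trimethoxyphenyl)methyl]-4-oxobutanoate (syn-aldol adduct) | O[C@H](c1cc(OC)c(OC)c(OC)c1)[C@@H](C(=O)N1[C@@H](Cc2ccccc2)COC1=O)CC(=O)OC | intermediate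
6 | (4S)-4-benzyl-3-{[(2S,3S)-5-oxo-2-(3,4,5-trimethoxyphenyl)oxolan-3-yl]carbonyl}-1,3-oxazolidin-2-one | O=C1O[C@H](c2cc(OC)c(OC)c(OC)c2)[C@@H](C(=O)N2[C@@H](Cc3ccccc3)COC2=O)C1 | intermediate
7 | (2S,3S)-5-oxo-2-(3,4,5-trimethoxyphenyl)oxolane-3-carboperoxoic acid | O=C1O[C@H](c2cc(OC)c(OC)c(OC)c2)[C@@H](C(=O)OO)C1 | intermediate
8 | (2S,3S)-5-oxo-2-(3,4,5-trimethoxyphenyl)oxolane-3-carboxylic acid | O=C1O[C@H](c2cc(OC)c(OC)c(OC)c2)[C@@H](C(=O)O)C1 | intermediate
9 | (4R,5S)-4-(hydroxymethyl)-5-(3,4,5-trimethoxyphenyl)oxolan-2-one | O=C1O[C@H](c2cc(OC)c(OC)c(OC)c2)[C@@H](CO)C1 | intermediate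
10 | vanillin (4-hydroxy-3-methoxybenzaldehyde) | COc1cc(C=O)ccc1O | starting material
11 | 4-{[tert-butyl(dimethyl)silyl]oxy}-3-methoxybenzaldehyde | COc1cc(C=O)ccc1O[Si](C)(C)C(C)(C)C | intermediate
12 | (4-{[tert-butyl(dimethyl)silyl]oxy}-3-methoxyphenyl)methanol | COc1cc(CO)ccc1O[Si](C)(C)C(C)(C)C | intermediate
13 | (4-{[tert-butyl(dimethyl)silyl]oxy}-3-methoxyphenyl)methyl 2,2,2-trichloroethanimidate | COc1cc(COC(=N)C(Cl)(Cl)Cl)ccc1O[Si](C)(C)C(C)(C)C | intermediate
14 | (4R,5S)-4-{[(4-{[tert-butyl(dimethyl)silyl]oxy}-3-methoxyphenyl)methoxy]methyl}-5-(3,4,5-trimethoxyphenyl)oxolan-2-one | O=C1O[C@H](c2cc(OC)c(OC)c(OC)c2)[C@@H](COCc2ccc(O[Si](C)(C)C(C)(C)C)c(OC)c2)C1 | intermediate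
15 | (4R,5S)-4-{[(4-{[tert-butyl(dimethyl)silyl]oxy}-3-methoxyphenyl)methoxy]methyl}-3-(trifluoroacetyl)-5-(3,4,5-trimethoxyphenyl)oxolan-2-one (C3 epimers and enol form) | O=C1O[C@H](c2cc(OC)c(OC)c(OC)c2)[C@@H](COCc2ccc(O[Si](C)(C)C(C)(C)C)c(OC)c2)C1C(=O)C(F)(F)F | intermediate
16 | (4R,5S)-3-diazo-4-{[(4-{[tert-butyl(dimethyl)silyl]oxy}-3-methoxyphenyl)methoxy]methyl}-5-(3,4,5-trimethoxyphenyl)oxolan-2-one (4,5-trans) | O=C1O[C@H](c2cc(OC)c(OC)c(OC)c2)[C@@H](COCc2ccc(O[Si](C)(C)C(C)(C)C)c(OC)c2)C1=[N+]=[N-] | intermediate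
17 | (3S,3aR,6R,6aS)-6-(4-{[tert-butyl(dimethyl)silyl]oxy}-3-methoxyphenyl)-3-(3,4,5-trimethoxyphenyl)tetrahydro-1H,3H-furo[3,4-c]furan-1-one | COc1cc([C@H]2[C@H]3C(=O)O[C@H](c4cc(OC)c(OC)c(OC)c4)[C@H]3CO2)ccc1O[Si](C)(C)C(C)(C)C | intermediate
18 | (3S,3aR,6R,6aS)-6-(4-{[tert-butyl(dimethyl)silyl]oxy}-3-methoxyphenyl)-3-(3,4,5-trimethoxyphenyl)tetrahydro-1H,3H-furo[3,4-c]furan-1-ol (anomer mixture) | COc1cc([C@H]2[C@H]3C(O)O[C@H](c4cc(OC)c(OC)c(OC)c4)[C@H]3CO2)ccc1O[Si](C)(C)C(C)(C)C | intermediate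
19 | (1R,3aR,4S,6aR)-1-(4-{[tert-butyl(dimethyl)silyl]oxy}-3-methoxyphenyl)-4-(3,4,5-trimethoxyphenyl)tetrahydro-1H,3H-furo[3,4-c]furan | COc1cc([C@H]2[C@H]3CO[C@H](c4cc(OC)c(OC)c(OC)c4)[C@H]3CO2)ccc1O[Si](C)(C)C(C)(C)C | intermediate
20 | 2-methoxy-4-[(1R,3aR,4S,6aR)-4-(3,4,5-trimethoxyphenyl)tetrahydro-1H,3H-furo[3,4-c]furan-1-yl]phenol | COc1cc([C@H]2[C@H]3CO[C@H](c4cc(OC)c(OC)c(OC)c4)[C@H]3CO2)ccc1O | intermediate
21 | 4-{[(3R,4R,5S)-4-(hydroxymethyl)-5-(3,4,5-trimethoxyphenyl)oxolan-3-yl]methyl}-2-methoxyphenol | COc1cc(C[C@H]2CO[C@H](c3cc(OC)c(OC)c(OC)c3)[C@H]2CO)ccc1O | target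

Total step count: 14. Longest linear sequence: 11 steps (steps 1–4 and 8–14).

Steps most likely to fail

Step 10. The carbene may undergo 1,2-hydride migration from the neighbouring ring C–H, or dimerise, faster than it inserts into the benzylic C–H bond. The fallback makes the same C–C bond by an aldol condensation and sets the 3,4-cis relation by hydrogenation; it sets out from 9 and comes back to the route at the target 21.
- Silylation of 9 (t-BuPh2SiCl, imidazole, DMF) gives (4R,5S)-4-({[tert-butyl(diphenyl)silyl]oxy}methyl)-5-(3,4,5-trimethoxyphenyl)oxolan-2-one F1.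
- Its lithium enolate (LiN(SiMe3)2, THF, −78 °C) adds to aldehyde 11 to give the carbinol mixture (4R,5S)-3-[(4-{[tert-butyl(dimethyl)silyl]oxy}-3-methoxyphenyl)(hydroxy)methyl]-4-({[tert-butyl(diphenyl)silyl]oxy}methyl)-5-(3,4,5-trimethoxyphenyl)oxolan-2-one F2.
- Acid-catalysed dehydration (p-TsOH cat., toluene, 60 °C) gives the (3E,4R,5S)-3-benzylidene lactone F3.
- Hydrogenation (H2, 10% Pd/C, EtOAc, rt) from the face opposite the C4 substituent should give the (3R,4R,5S)-3-benzyl lactone F4, with the benzyl group cis to the C4 arm.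
- i-Bu2AlH (−78 °C) gives the (3R,4R,5S)-lactol F5, and Et3SiH/BF3·OEt2 (−78 °C) the (2S,3R,4R)-oxolane bis-silyl ether F6.
- Bu4NF removes both silyl groups to give 21.

Step 14. Site selectivity of the benzylic C–O ionisation may be lost, or prolonged acid exposure may ionise the trimethoxyphenyl-bearing carbon of the product and lead to over-reduction or Friedel–Crafts closure onto the guaiacyl ring. The fallback sets out from 20 and comes back at 21. It is a hydrogenolysis under neutral conditions (H2, 1 atm, 10% Pd/C, EtOH, rt, stopped after one equivalent of hydrogen). The strained, phenol-bearing endo benzylic C–O bond of ring B is expected to be cleaved first, and no cation is formed. It makes no new compound (entry F0).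

Step 8. The electron-rich imidate may rearrange or self-condense before it benzylates the alcohol, and acid may promote acyl migration in 9. The fallback is a reductive etherification that uses the aldehyde as benzyl donor; it sets out from 9 and comes back at 14. Silylation (Me3SiCl, Et3N, CH2Cl2) gives (4R,5S)-4-{[(trimethylsilyl)oxy]methyl}-5-(3,4,5-trimethoxyphenyl)oxolan-2-one F7. With aldehyde 11, Et3SiH and catalytic Me3SiOTf (CH2Cl2, −78 °C), F7 is converted into 14; steps 6 and 7 are then not needed.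

Further compounds
F1 | step 10 | (4R,5S)-4-({[tert-butyl(diphenyl)silyl]oxy}methyl)-5-(3,4,5-trimethoxyphenyl)oxolan-2-one | O=C1O[C@H](c2cc(OC)c(OC)c(OC)c2)[C@@H](CO[Si](c2ccccc2)(c2ccccc2)C(C)(C)C)C1
F2 | step 10 | (4R,5S)-3-[(4-{[tert-butyl(dimethyl)silyl]oxy}-3-methoxyphenyl)(hydroxy)methyl]-4-({[tert-butyl(diphenyl)silyl]oxy}methyl)-5-(3,4,5-trimethoxyphenyl)oxolan-2-one (mixture at C3 and the carbinol carbon) | O=C1O[C@H](c2cc(OC)c(OC)c(OC)c2)[C@@H](CO[Si](c2ccccc2)(c2ccccc2)C(C)(C)C)C1C(O)c1ccc(O[Si](C)(C)C(C)(C)C)c(OC)c1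
F3 | step 10 | (3E,4R,5S)-3-[(4-{[tert-butyl(dimethyl)silyl]oxy}-3-methoxyphenyl)methylidene]-4-({[tert-butyl(diphenyl)silyl]oxy}methyl)-5-(3,4,5-trimethoxyphenyl)oxolan-2-one | O=C1O[C@H](c2cc(OC)c(OC)c(OC)c2)[C@@H](CO[Si](c2ccccc2)(c2ccccc2)C(C)(C)C)/C1=C\c1ccc(O[Si](C)(C)C(C)(C)C)c(OC)c1
F4 | step 10 | (3R,4R,5S)-3-[(4-{[tert-butyl(dimethyl)silyl]oxy}-3-methoxyphenyl)methyl]-4-({[tert-butyl(diphenyl)silyl]oxy}methyl)-5-(3,4,5-trimethoxyphenyl)oxolan-2-one | O=C1O[C@H](c2cc(OC)c(OC)c(OC)c2)[C@@H](CO[Si](c2ccccc2)(c2ccccc2)C(C)(C)C)[C@H]1Cc1ccc(O[Si](C)(C)C(C)(C)C)c(OC)c1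
F5 | step 10 | (3R,4R,5S)-3-[(4-{[tert-butyl(dimethyl)silyl]oxy}-3-methoxyphenyl)methyl]-4-({[tert-butyl(diphenyl)silyl]oxy}methyl)-5-(3,4,5-trimethoxyphenyl)oxolan-2-ol (anomer mixture) | OC1O[C@H](c2cc(OC)c(OC)c(OC)c2)[C@@H](CO[Si](c2ccccc2)(c2ccccc2)C(C)(C)C)[C@H]1Cc1ccc(O[Si](C)(C)C(C)(C)C)c(OC)c1
F6 | step 10 | (2S,3R,4R)-4-[(4-{[tert-butyl(dimethyl)silyl]oxy}-3-methoxyphenyl)methyl]-3-({[tert-butyl(diphenyl)silyl]oxy}methyl)-2-(3,4,5-trimethoxyphenyl)oxolane | C1O[C@H](c2cc(OC)c(OC)c(OC)c2)[C@@H](CO[Si](c2ccccc2)(c2ccccc2)C(C)(C)C)[C@H]1Cc1ccc(O[Si](C)(C)C(C)(C)C)c(OC)c1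
F0 | step 14 | none | none
F7 | step 8 | (4R,5S)-4-{[(trimethylsilyl)oxy]methyl}-5-(3,4,5-trimethoxyphenyl)oxolan-2-one | O=C1O[C@H](c2cc(OC)c(OC)c(OC)c2)[C@@H](CO[Si](C)(C)C)C1
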